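## Structural features

The target is a bridged bicyclic lactam: an azepan-2-one and a nine-membered ring share the nitrogen atom, the amide carbonyl and its α-carbon, so the amide C=O is the one-atom bridge of a 1-azabicyclo[6.4.1]tridecane. The nine-membered ring also holds a ketone. An α-methyl-γ-butyrolactone is cis-fused to it across the O-bearing carbon and the ketone α-methine, and a second, cis-2,4-disubstituted γ-butyrolactone hangs from the N-bearing carbon. Of the eight stereocentres, five are contiguous (lactam α-carbon R, ethyl carbon R, O–CH S, ring-fusion CH S, CH–CH3 S). The other three lie on the nitrogen side (N–CH S next to the pendant lactone O–CH S, and the remote CH–CH3 S). The ring-fusion methine is α to the ketone and β to the lactone oxygen, so it can epimerise or lose the lactone oxygen by E1cB. The ketone is also a β-amido ketone, and both lactones are acyl donors toward any free amine. The real difficulty is the medium ring with its bridgehead amide and the stereo-array around it, since direct closure of a nine-membered ring is entropically and transannularly poor. The feature used here is that the ketone and the lactam carbonyl are 1,5-related through nitrogen (O=C–CH2–CH–N–C=O) and that the ketone α-methine is the lactone ring-fusion carbon. Joining the lactam carbonyl carbon back to that methine contracts the nine-membered ring to a cyclopentanone whose quaternary ring-fusion carbon carries the amino acyl chain.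

## Logic of the disconnections

**24 to 22.** The bond from nitrogen to the ring CH2 of the azepanone is cut. It is the one bond that can be made last without base, through an N-acyliminium ion, and cutting it removes the bridged bicycle. What remains is the monocyclic lactam 22 with a masked aldehyde on a four-carbon chain. No stereocentre is involved. The forward step must ionise the acetal and reduce the iminium ion (via 23) without reducing the ketone or touching the β-acyloxy ketone.

**22 to 20 (stored as 19).** The lactam N–C(=O) bond is cut and the carbonyl carbon is re-joined to the ketone α-methine. The nine-membered ring becomes a cyclopentanone, and the epimerisable ring-fusion centre becomes a quaternary carbon whose configuration is fixed by the cis fusion of a bicyclo[3.3.0] system. The forward step needs the amine to attack the ring ketone and not the pendant lactone, the fragmentation to beat simple imine formation, and the enol to ketonise to the cis-fused product.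

**19 to 18.** The bond from the ethyl group to its ring carbon is cut, giving an enone. The ethyl centre and the neighbouring chain-bearing centre then derive from one conjugate addition and one thermodynamic protonation. The forward step must add to the convex face, anti to the lactone oxygen, and must leave two ketones and two lactones alone.

**18 to 17, then 15 plus 16.** The bond from the methyl-bearing carbon to the quaternary carbon is cut, then the ester C–O bond. A tether through the ring oxygen is the only way to bring the propionate unit to the face cis to that oxygen, and an SN2 displacement fixes the methyl centre from a chiral-pool acid. The forward steps need selective esterification of the alcohol beside an enolised diketone, C- rather than O-alkylation, and no loss of configuration at the C–Br centre.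

**15 to 14 to 13, then 12 plus 7.** The bond from the ring to the side-chain carbonyl carbon is cut at the aldol oxidation level. Doing this while the ring is still an enone is deliberate: the α'-enolate of a 4-silyloxycyclopentenone cannot expel the silyloxy group without forming a cyclopentadienone. The gain is full convergence of the two halves. The forward step needs regioselective α'-deprotonation and an aldehyde that survives an enolate.

**12 to 9 plus 11 (from 10); 9 to 8.** The sp2–sp3 bond between the enone α-carbon and the acetal chain is cut. The chain comes from a terminal alkene by hydroboration and the enone from a commercial chiral cyclopentenone by α-iodination. The forward coupling must tolerate the silyl ether and the acetal.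

**7 to 6 to 5, then 2 plus 3; 2 to 1.** The pendant lactone is opened at its C–O bond and cut between the carbinol carbon and the neighbouring CH2. This leads to an α-amino aldehyde, masked as a lactol, and a 2-(alkoxycarbonyl)allyl unit. The N-bearing centre comes from the chiral pool. The forward steps must set the carbinol centre syn to nitrogen and the methyl centre cis on the lactone.

## Other disconnections considered

**Alternative 1:** The cut is the bond from the methyl-bearing carbon to the ring-fusion carbon, together with the C–O bond of the future ketone, on an intact nine-membered bridged lactam. In the forward direction the mixed bromoacetal A1 of a nine-membered (Z)-cycloalkenol would be treated with Bu3SnH under air. The radical at the bromo carbon should close 5-exo onto the near alkene carbon, and the ring radical should be captured by O2 to give the lactol ether A2. Oxidation of the lactol ether and the carbinol would then give the target.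

- In its favour: the annulation is late, the tether enforces cis fusion, and cyclisation onto a disubstituted cis alkene is fast enough to precede oxygen capture. The nitrogen is already a tertiary lactam, so no free amine ever meets a lactone; on this point the alternative is better than the chosen plan.
- Against it: A1 presupposes that the nine-membered ring with its bridgehead amide has been closed directly by some other reaction. The methyl centre is set only by the preference of a radical transition state. The ring-fusion centre is set on a conformationally mobile medium ring. Oxygen capture must also win over reduction by the tin hydride.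
- Comparison: on structure both plans build the cis lactone through an oxygen tether, but the chosen plan fixes the methyl centre by SN2. On mechanism it is a radical chain against ionic steps. On step economy the alternative needs two oxidation-level corrections after its key step and a medium-ring closure before it, whereas the chosen plan needs one step after the key step and never closes a medium ring end to end.

**Alternative 2:** The cuts are the amide N–C(=O) bond and the bond from the lactam α-carbon to the ethyl-bearing carbon, with nitrogen re-joined to the future ring-fusion carbon as a pyrrolidine. In the forward direction the 2-butenylpyrrolidine A3, made from trans-4-hydroxy-L-proline, would be acylated by 6-chlorohexanoyl fluoride A4 with Al(CH3)3. The acylammonium enolate should rearrange [3,3] to the nine-membered lactam A5 with an E ring alkene.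

- In its favour: like the chosen plan it makes the medium ring by rearrangement of a small ring, and on that point the two are equal. It creates the ethyl and lactam α-centres in one step through an ordered transition state, and it takes the N-bearing centre from a cheap amino acid.
- Against it: A5 is far from the target. The E alkene must be turned into the cis-fused lactone with control of both new centres on a planar-chiral ring. The silyloxy carbon must be oxidised. The pendant lactone must be built late from a CH2O group by an aldehyde allylation next to an amide. The benzyl group must be removed and the chloride closed onto nitrogen with base, in a molecule that by then holds a β-acyloxy ketone. Whether chair or boat topology relays the right configuration from A3 is also open.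
- Comparison: on structure the alternative brings two of eight centres into the key step, against seven carried into step 13 and one set there. On mechanism both are fragmentative ring enlargements. On step economy the alternative is clearly longer after its key step.

**Alternative 3:** The cut is the bond from the ethyl-bearing carbon to the O-bearing carbon. In the forward direction CrCl2 would reduce the allylic bromide of the propylidene caprolactam aldehyde A6 to an allylchromium species. This should add through its ethyl-bearing terminus to the aldehyde and close the nine-membered ring, giving the hydroxy ester A7 with an unsaturated azepanone.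

- In its favour: the azepanone and both N–C bonds are in place before the medium ring is made, so no late N-alkylation is needed, and the ketone is masked as a silyl ether, which removes the β-elimination problem. On both points it is better than the chosen plan. Organochromium additions tolerate esters, lactones and lactams.
- Against it: it is a direct nine-membered closure, needing high dilution and a large excess of the chromium salt. The relative and facial selectivity of a medium-ring allylation is hard to predict. The ring alkene must then be reduced with control of the lactam α-centre. A6 needs a long linear synthesis of a stereotriad that carries an aldehyde and an allylic bromide at once.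
- Comparison: on structure the alternative sets two centres in the key step but leaves a third to a later reduction. On mechanism it is an end-to-end closure, against a fragmentation. On step economy the redox and lactonisation steps after A7 outnumber the single step after 22.

Key step: step 13

Remark (check of the structures): the descriptors of 20, 22 and 24 were derived independently and agree (R at the lactam α-carbon and the ethyl carbon, S at the other centres), so no structure was changed; the amine of 20 can, however, reach two carbonyl groups through a six-membered ring, the cyclopentanone and the pendant lactone, and step 13 is designed with this in mind.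

Remark (design of the precursor): 20 is not storable, so it is carried as its benzyl carbamate 19 and released in the flask; the methyl centre of the fused lactone is fixed by an SN2 step, not by a cyclisation preference.

Remark (assumption on supply): 1, 8, 10 and 16 are taken as commercial; if not, each is one routine step from L-homoserine, (S)-4-hydroxycyclopent-2-en-1-one, allylmagnesium bromide with trimethyl orthoformate, and L-alanine.

## Steps

Step 1
Reactants: 1 benzyl N-[(3S)-2-oxooxolan-3-yl]carbamate (N-Cbz-L-homoserine lactone)
Product: 2 benzyl N-[(3S)-2-hydroxyoxolan-3-yl]carbamate (lactol, both anomers)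
Conditions: i-Bu2AlH, CH2Cl2, −78 °C; aq. Rochelle salt
Reagents that add atoms: none
Why: Partial reduction of a γ-lactone by i-Bu2AlH stops at the tetrahedral aluminate at −78 °C; the carbamate N–H takes one equivalent and the α-stereocentre is not enolised.

Step 2
Reactants: 2 benzyl N-[(3S)-2-hydroxyoxolan-3-yl]carbamate; 3 ethyl 2-(bromomethyl)prop-2-enoate
Product: 5 benzyl N-[(1S)-3-hydroxy-1-[(2S)-4-methylidene-5-oxooxolan-2-yl]propyl]carbamate, via hydroxy ester 4 (not isolated)
Conditions: In powder, THF–H2O (1:1), rt; then TsOH·H2O (cat.), CH2Cl2, rt
Reagents that add atoms: none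
Why: Barbier-type allylation: the lactol reacts through its open hydroxy aldehyde, and the allylindium reagent should add under chelation (Cram chelate) control between the aldehyde oxygen and the N–H carbamate, placing the new hydroxyl syn to nitrogen (S); the γ-hydroxy ester 4 then closes to the five-membered lactone under acid, the primary hydroxyl being too remote to compete.

Step 3
Reactants: 5 benzyl N-[(1S)-3-hydroxy-1-[(2S)-4-methylidene-5-oxooxolan-2-yl]propyl]carbamate
Product: 6 benzyl N-[(1S)-3-hydroxy-1-[(2S,4S)-4-methyl-5-oxooxolan-2-yl]propyl]carbamate
Conditions: H2 (3 atm), RhCl(PPh3)3 (5 mol%), benzene–EtOH (1:1), rt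
Reagents that add atoms: none
Why: Homogeneous hydrogenation with RhCl(PPh3)3 reduces the 1,1-disubstituted exocyclic alkene without hydrogenolysis of the benzyl carbamate; hydrogen should be delivered to the lactone face opposite the C2 substituent, giving the cis (2S,4S) lactone.

Step 4
Reactants: 6 benzyl N-[(1S)-3-hydroxy-1-[(2S,4S)-4-methyl-5-oxooxolan-2-yl]propyl]carbamate
Product: 7 benzyl N-[(1S)-1-[(2S,4S)-4-methyl-5-oxooxolan-2-yl]-3-oxopropyl]carbamate
Conditions: Dess–Martin periodinane, NaHCO3, CH2Cl2, 0 °C to rt
Reagents that add atoms: none
Why: Dess–Martin oxidation of the primary alcohol under buffered, non-basic conditions, chosen because the β-carbamoyl aldehyde would lose the carbamate by E1cB with base; 7 is used at once.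

Step 5
Reactants: 8 (4S)-4-(tert-butyldimethylsilyloxy)cyclopent-2-en-1-one
Product: 9 (4S)-4-(tert-butyldimethylsilyloxy)-2-iodocyclopent-2-en-1-one
Conditions: I2, pyridine, CH2Cl2, 0 °C to rt
Reagents that add atoms: iodine, II
Why: α-Iodination of a cyclic enone by conjugate addition of pyridine, iodination of the enolate and elimination; the silyl ether and the stereocentre are not involved.

Step 6
Reactants: 10 4,4-dimethoxybut-1-ene; 9 (4S)-4-(tert-butyldimethylsilyloxy)-2-iodocyclopent-2-en-1-one
Product: 12 (4S)-4-(tert-butyldimethylsilyloxy)-2-(4,4-dimethoxybutyl)cyclopent-2-en-1-one, via alkylborane 11 (not isolated)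
Conditions: 9-BBN, THF, 0 °C to rt; then 9, PdCl2(dppf) (5 mol%), AsPh3, Cs2CO3, DMF–THF–H2O, rt
Reagents that add atoms: none
Why: Anti-Markovnikov hydroboration of the terminal alkene gives the B-alkyl borane 11, which undergoes B-alkyl Suzuki–Miyaura coupling with the α-iodo enone under zerovalent palladium catalysis; the mild aqueous base leaves the silyl ether and the acetal intact.

Step 7
Reactants: 12 (4S)-4-(tert-butyldimethylsilyloxy)-2-(4,4-dimethoxybutyl)cyclopent-2-en-1-one; 7 benzyl N-[(1S)-1-[(2S,4S)-4-methyl-5-oxooxolan-2-yl]-3-oxopropyl]carbamate
Product: 13 benzyl N-[(1S)-3-[(1S,5R)-5-(tert-butyldimethylsilyloxy)-3-(4,4-dimethoxybutyl)-2-oxocyclopent-3-en-1-yl]-3-hydroxy-1-[(2S,4S)-4-methyl-5-oxooxolan-2-yl]propyl]carbamate (both carbinol epimers; silyloxy group and side chain trans)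
Conditions: LiN(i-Pr)2, THF, −78 °C (12 in excess); then 7, −78 °C; AcOH, −78 °C
Reagents that add atoms: none
Why: Kinetic α'-deprotonation gives the cross-conjugated lithium enolate, which adds to the aldehyde (aldol addition) anti to the silyloxy group; this enolate cannot expel the β-silyloxy group because that would form a cyclopentadienone, which is why the side chain is attached while the ring is still an enone; the carbinol centre and the new ring centre both become sp2 later, so their configuration is of no consequence (the silyloxy carbon is now labelled R only because of the new neighbour).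

Step 8
Reactants: 13 the aldol adduct of step 7
Product: 14 benzyl N-[(1S)-3-[(5R)-5-(tert-butyldimethylsilyloxy)-3-(4,4-dimethoxybutyl)-2-oxocyclopent-3-en-1-yl]-1-[(2S,4S)-4-methyl-5-oxooxolan-2-yl]-3-oxopropyl]carbamate (keto–enol mixture at ring C1)
Conditions: Dess–Martin periodinane, NaHCO3, CH2Cl2, 0 °C
Reagents that add atoms: none
Why: Dess–Martin oxidation of a β-hydroxy ketone to the 1,3-diketone; the bicarbonate buffer protects the acetal and the silyl ether, and a small excess of oxidant avoids hydroxylation of the diketone.

Step 9
Reactants: 14 the silyl-protected diketone of step 8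
Product: 15 benzyl N-[(1S)-3-[(5R)-3-(4,4-dimethoxybutyl)-5-hydroxy-2-oxocyclopent-3-en-1-yl]-1-[(2S,4S)-4-methyl-5-oxooxolan-2-yl]-3-oxopropyl]carbamate
Conditions: HF·pyridine, pyridine, THF, 0 °C to rt
Reagents that add atoms: none
Why: Fluoride cleavage of the secondary allylic silyl ether in a pyridine-buffered medium that leaves the dimethyl acetal; no base is present, so the β-hydroxy diketone should not open by retro-aldol, and dehydration would again require a cyclopentadienone.

Step 10
Reactants: 15 the hydroxy diketone of step 9; 16 (2S)-2-bromopropanoic acid
Product: 17 (1S)-5-[(3S)-3-(benzyloxycarbonylamino)-3-[(2S,4S)-4-methyl-5-oxooxolan-2-yl]propanoyl]-3-(4,4-dimethoxybutyl)-4-oxocyclopent-2-en-1-yl (2S)-2-bromopropanoate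
Conditions: PPh3, DIAD (betaine pre-formed), THF, −20 to 0 °C
Reagents that add atoms: none
Why: Mitsunobu esterification: the carboxylic acid is far more acidic than the diketone enol and is the only nucleophile, so the secondary allylic alcohol alone is esterified, with inversion; this turns the carbinol configuration inherited from 8 into that of the lactone oxygen of the target, and the C–Br centre of 16 is not touched.

Step 11
Reactants: 17 the bromopropanoate of step 10
Product: 18 benzyl N-[(1S)-3-[(1S,4S,5S)-7-(4,4-dimethoxybutyl)-4-methyl-3,6-dioxo-2-oxabicyclo[3.3.0]oct-7-en-5-yl]-1-[(2S,4S)-4-methyl-5-oxooxolan-2-yl]-3-oxopropyl]carbamate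
Conditions: Cs2CO3, MeCN, 0 °C to rt, dilute
Reagents that add atoms: none
Why: Intramolecular C-alkylation (5-exo-tet) of the soft 1,3-diketone enolate by the α-bromo ester forms the lactone C–C bond and the quaternary carbon; the tether delivers the electrophile on the face of the ester oxygen, so the lactone is cis-fused and the acyl chain is on the opposite face, and SN2 inversion of the (S) bromide sets the methyl-bearing carbon S with methyl on the convex face; O-alkylation would need a seven-membered ring, and β-elimination would again give a cyclopentadienone.

Step 12
Reactants: 18 the bicyclic enone lactone of step 11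
Product: 19 benzyl N-[(1S)-3-[(1S,4S,5S,7R,8R)-7-(4,4-dimethoxybutyl)-8-ethyl-4-methyl-3,6-dioxo-2-oxabicyclo[3.3.0]octan-5-yl]-1-[(2S,4S)-4-methyl-5-oxooxolan-2-yl]-3-oxopropyl]carbamate
Conditions: EtMgBr, CuBr·SMe2, THF, −78 to −40 °C; aq. NH4Cl; then Et3N, CH2Cl2, rt
Reagents that add atoms: ethylmagnesium bromide, CC[Mg]Br
Why: Conjugate addition of an ethylcuprate to the α-substituted cyclopentenone from the convex face, anti to the lactone oxygen on the neighbouring carbon, sets the ethyl carbon R; protonation followed by mild base equilibration at the only enolisable α-carbon places the acetal chain trans to ethyl (R), and the cuprate does not add to the hindered ketone or the lactones at low temperature.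

Step 13
Reactants: 19 the N-benzyloxycarbonyl diketone of step 12
Product: 22 nine-membered keto lactam (secondary amide, cis-fused methyl lactone, dimethoxybutyl chain on the lactam α-carbon), via amino diketone 20 (not isolated), via bicyclic carbinolamine 21 (not isolated)
Conditions: H2 (1 atm), Pd/C, AcOH (2 equiv), EtOAc, rt; filter; toluene, 40 °C
Reagents that add atoms: none
Why: Hydrogenolysis of the benzyl carbamate frees amine 20, held mostly as its acetate; the free base adds to the cyclopentanone carbonyl in a 6-exo-trig closure to give the fused carbinolamine 21. 21 collapses by breaking the bond from the carbinolamine carbon to the quaternary carbon, which forms the amide and releases the enol of the side-chain ketone; this is the amine-triggered retro-Claisen (transamidation) ring enlargement known for 2-acylcycloalkanones with an amine on the acyl chain, a four-atom expansion. The nine-membered ring is therefore not closed end to end but arises by fragmentation of the shared bond of the 6/5 bicycle, driven by amide formation, loss of the strained cis-bicyclo[3.3.0] system and the fact that the quaternary 1,3-diketone cannot enolise. The one new stereocentre, the ring-fusion CH, is set when the enol ketonises; the centre stays epimerisable under the acetate buffer, so the outcome should be thermodynamic, with the ketone carbon cis to the ring carbon on the O-bearing centre and trans to the neighbouring methyl group, as in 22. The selectivity needed is attack at the ring ketone and not at the pendant lactone carbonyl, which is also six atoms away: the ketone is the better electrophile, 21 is an unstrained fused bicycle whereas the lactone route must pass a 2-aza-7-oxabicyclo[2.2.1]heptane, and acetic acid catalyses carbonyl addition while keeping the concentration of free amine low. The side-chain ketone would require a four-membered ring and is out of reach. No base is present, and the lactone C–O bond lies close to the nodal plane of the enol, so loss of the lactone oxygen by E1cB is not expected. The chain-bearing centre next to the new amide carbonyl is not touched.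

Step 14
Reactants: 22 the nine-membered keto lactam of step 13
Product: 24 target (1-azabicyclo[6.4.1]tridecane keto lactam with both lactones), via methoxy aminal 23 (not isolated)
Conditions: CF3CO2H, CH2Cl2, 0 °C; then Et3SiH, 0 °C to rt
Reagents that add atoms: none
Why: Acid ionises the dimethyl acetal and the lactam nitrogen closes the seven-membered ring to the methoxy aminal 23, which ionises to the N-acyliminium ion and is reduced by hydride transfer from Et3SiH (ionic hydrogenation, reductive N-alkylation of an amide by an acetal); the silane is added after cyclisation so that the acetal is not reduced to a methyl ether, no stereocentre is formed, and the non-basic medium spares the β-acyloxy ketone.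

## Compound list

1 | benzyl N-[(3S)-2-oxooxolan-3-yl]carbamate | O=C1OCC[C@@H]1NC(=O)OCc1ccccc1 | starting material
2 | benzyl N-[(3S)-2-hydroxyoxolan-3-yl]carbamate (anomers) | OC1OCC[C@@H]1NC(=O)OCc1ccccc1 | intermediate
3 | ethyl 2-(bromomethyl)prop-2-enoate | C=C(CBr)C(=O)OCC | starting material
4 | ethyl (4S,5S)-5-(benzyloxycarbonylamino)-4,7-dihydroxy-2-methylideneheptanoate | CCOC(=O)C(=C)C[C@H](O)[C@H](CCO)NC(=O)OCc1ccccc1 | intermediate
5 | benzyl N-[(1S)-3-hydroxy-1-[(2S)-4-methylidene-5-oxooxolan-2-yl]propyl]carbamate | OCC[C@H](NC(=O)OCc1ccccc1)[C@@H]1CC(=C)C(=O)O1 | intermediate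
6 | benzyl N-[(1S)-3-hydroxy-1-[(2S,4S)-4-methyl-5-oxooxolan-2-yl]propyl]carbamate | OCC[C@H](NC(=O)OCc1ccccc1)[C@@H]1C[C@H](C)C(=O)O1 | intermediate
7 | benzyl N-[(1S)-1-[(2S,4S)-4-methyl-5-oxooxolan-2-yl]-3-oxopropyl]carbamate | O=CC[C@H](NC(=O)OCc1ccccc1)[C@@H]1C[C@H](C)C(=O)O1 | intermediate
8 | (4S)-4-(tert-butyldimethylsilyloxy)cyclopent-2-en-1-one | O=C1C=C[C@@H](O[Si](C)(C)C(C)(C)C)C1 | starting material
9 | (4S)-4-(tert-butyldimethylsilyloxy)-2-iodocyclopent-2-en-1-one | O=C1C(I)=C[C@@H](O[Si](C)(C)C(C)(C)C)C1 | intermediate
10 | 4,4-dimethoxybut-1-ene | C=CCC(OC)OC | starting material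
11 | 9-(4,4-dimethoxybutyl)-9-borabicyclo[3.3.1]nonane | COC(OC)CCCB1C2CCCC1CCC2 | intermediate
12 | (4S)-4-(tert-butyldimethylsilyloxy)-2-(4,4-dimethoxybutyl)cyclopent-2-en-1-one | O=C1C(CCCC(OC)OC)=C[C@@H](O[Si](C)(C)C(C)(C)C)C1 | intermediate
13 | aldol adduct: benzyl N-[(1S)-3-[(1S,5R)-5-(tert-butyldimethylsilyloxy)-3-(4,4-dimethoxybutyl)-2-oxocyclopent-3-en-1-yl]-3-hydroxy-1-[(2S,4S)-4-methyl-5-oxooxolan-2-yl]propyl]carbamate (carbinol epimers) | O=C1C(CCCC(OC)OC)=C[C@@H](O[Si](C)(C)C(C)(C)C)[C@@H]1C(O)C[C@H](NC(=O)OCc1ccccc1)[C@@H]1C[C@H](C)C(=O)O1 | intermediate
14 | silyl-protected diketone: benzyl N-[(1S)-3-[(5R)-5-(tert-butyldimethylsilyloxy)-3-(4,4-dimethoxybutyl)-2-oxocyclopent-3-en-1-yl]-1-[(2S,4S)-4-methyl-5-oxooxolan-2-yl]-3-oxopropyl]carbamate | O=C1C(CCCC(OC)OC)=C[C@@H](O[Si](C)(C)C(C)(C)C)C1C(=O)C[C@H](NC(=O)OCc1ccccc1)[C@@H]1C[C@H](C)C(=O)O1 | intermediate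
15 | hydroxy diketone: benzyl N-[(1S)-3-[(5R)-3-(4,4-dimethoxybutyl)-5-hydroxy-2-oxocyclopent-3-en-1-yl]-1-[(2S,4S)-4-methyl-5-oxooxolan-2-yl]-3-oxopropyl]carbamate | O=C1C(CCCC(OC)OC)=C[C@@H](O)C1C(=O)C[C@H](NC(=O)OCc1ccccc1)[C@@H]1C[C@H](C)C(=O)O1 | intermediate
16 | (2S)-2-bromopropanoic acid | C[C@H](Br)C(=O)O | starting material
17 | (1S)-5-[(3S)-3-(benzyloxycarbonylamino)-3-[(2S,4S)-4-methyl-5-oxooxolan-2-yl]propanoyl]-3-(4,4-dimethoxybutyl)-4-oxocyclopent-2-en-1-yl (2S)-2-bromopropanoate | O=C1C(CCCC(OC)OC)=C[C@H](OC(=O)[C@H](C)Br)C1C(=O)C[C@H](NC(=O)OCc1ccccc1)[C@@H]1C[C@H](C)C(=O)O1 | intermediate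
18 | benzyl N-[(1S)-3-[(1S,4S,5S)-7-(4,4-dimethoxybutyl)-4-methyl-3,6-dioxo-2-oxabicyclo[3.3.0]oct-7-en-5-yl]-1-[(2S,4S)-4-methyl-5-oxooxolan-2-yl]-3-oxopropyl]carbamate | C1=C(CCCC(OC)OC)C(=O)[C@@]2(C(=O)C[C@H](NC(=O)OCc3ccccc3)[C@@H]3C[C@H](C)C(=O)O3)[C@H](C)C(=O)O[C@@H]12 | intermediate
19 | benzyl N-[(1S)-3-[(1S,4S,5S,7R,8R)-7-(4,4-dimethoxybutyl)-8-ethyl-4-methyl-3,6-dioxo-2-oxabicyclo[3.3.0]octan-5-yl]-1-[(2S,4S)-4-methyl-5-oxooxolan-2-yl]-3-oxopropyl]carbamate | CC[C@H]1[C@@H]2OC(=O)[C@@H](C)[C@]2(C(=O)C[C@H](NC(=O)OCc2ccccc2)[C@@H]2C[C@H](C)C(=O)O2)C(=O)[C@@H]1CCCC(OC)OC | intermediate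
20 | amino diketone: (1S,4S,5S,7R,8R)-5-[(3S)-3-amino-3-[(2S,4S)-4-methyl-5-oxooxolan-2-yl]propanoyl]-7-(4,4-dimethoxybutyl)-8-ethyl-4-methyl-2-oxabicyclo[3.3.0]octane-3,6-dione | CC[C@H]1[C@@H]2OC(=O)[C@@H](C)[C@]2(C(=O)C[C@@H]([C@@H]2C[C@H](C)C(=O)O2)N)C(=O)[C@@H]1CCCC(OC)OC | intermediate
21 | bicyclic carbinolamine (nitrogen added to the cyclopentanone carbonyl; six-membered ring fused at the quaternary carbon; carbinolamine carbon undefined) | CC[C@H]1[C@@H]2OC(=O)[C@@H](C)[C@@]23C(=O)C[C@@H]([C@@H]2C[C@H](C)C(=O)O2)NC3(O)[C@@H]1CCCC(OC)OC | intermediate
22 | nine-membered keto lactam, secondary amide, cis-fused methyl lactone, 4,4-dimethoxybutyl chain on the lactam α-carbon | CC[C@H]1[C@@H]2OC(=O)[C@@H](C)[C@@H]2C(=O)C[C@@H]([C@@H]2C[C@H](C)C(=O)O2)NC(=O)[C@@H]1CCCC(OC)OC | intermediate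
23 | methoxy aminal: target skeleton with a methoxy group on the azepanone carbon next to nitrogen (that carbon undefined) | CC[C@H]1[C@@H]2OC(=O)[C@@H](C)[C@@H]2C(=O)C[C@@H]([C@@H]2C[C@H](C)C(=O)O2)N2C(OC)CCC[C@H]1C2=O | intermediate
24 | target CNP0311700.2: bridged azepanone/nine-membered keto lactam with cis-fused α-methyl lactone, ethyl group and pendant cis-2,4-disubstituted lactone | CC[C@H]1[C@@H]2OC(=O)[C@@H](C)[C@@H]2C(=O)C[C@@H]([C@@H]2C[C@H](C)C(=O)O2)N2CCCC[C@H]1C2=O | target

## Step count and least certain steps

Total: 14 steps. Longest linear sequence: 12 steps (from 1 through steps 1 to 4 and 7 to 14). The branch from 8 is 10 steps (steps 5 to 14).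

**Step 13 (key step).** The most likely failure is diversion of the freed amine into an O-to-N acyl shift onto the pendant lactone, because that carbonyl is reachable through a six-membered ring as well. A second risk is that the carbinolamine stalls as a cyclic imine, or that ketonisation of the enol gives the wrong ring-fusion epimer. Fallback, from 19 back to 22: the nitrogen is kept acylated. The carbamate of 19 is deprotonated with LiN(SiMe3)2 in THF at −78 °C so that the carbamate anion adds to the ring ketone and the alkoxide fragments; a cold acetic acid quench should give the N-benzyloxycarbonyl nine-membered imide F1. Hydrogenolysis (H2, Pd/C) then gives 22. In this order no free amine ever faces the pendant lactone, and addition of the carbamate anion to a lactone is reversible whereas the fragmentation is not.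

**Step 2.** The risk is poor facial selectivity in the addition to the α-amino aldehyde, since chelation by an N–H carbamate in water is only moderately organised and the free γ-hydroxyl may interfere. Fallback, from 1 back to 5: the lactone of 1 is opened with MeNHOMe·HCl and Al(CH3)3 to the hydroxy Weinreb amide F2, which is silylated (TBSCl, imidazole) to F3 and reduced with LiAlH4 at −78 °C to the open-chain aldehyde F4. Allylation with ethyl 2-(trimethylsilylmethyl)prop-2-enoate and SnCl4 at −78 °C, a Lewis acid that chelates aldehyde and carbamate, should give the syn hydroxy ester F5. This lactonises with acid to the silyl ether F6, and HF·pyridine returns 5.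

**Step 7.** The risk is proton transfer from the enolisable, β-carbamoyl aldehyde to the enolate, followed by loss of the carbamate, or retro-aldol on warming. Fallback, from 6 back to 14: the acyl group is brought in at the acid oxidation level. 6 is oxidised (TEMPO, PhI(OAc)2, MeCN–H2O) to the acid F7, which is converted with benzotriazole and SOCl2 into the N-acylbenzotriazole F8. The lithium enolate of 12 (LiN(SiMe3)2, two equivalents, −78 °C) is C-acylated by F8 to give 14 directly.

**Steps 10 and 11.** The risks are side reactions of the enolised diketone under Mitsunobu conditions (addition to the azo ester, retention through an acyloxyphosphonium ion), racemisation of the bromo ester by bromide exchange, and O-alkylation. Fallback, from 14 back to 18: the order of bond formation is reversed. The enolate of 14 (K2CO3, DMF) is alkylated by allyl (2S)-2-(trifluoromethylsulfonyloxy)propanoate anti to the silyloxy group, with inversion, to give the C-alkylated diketone F9. HF·pyridine gives the alcohol F10, and Pd(PPh3)4 with morpholine removes the allyl group to give the trans hydroxy acid F11. Mitsunobu lactonisation (PPh3, DIAD) with inversion at the carbinol then closes the cis-fused lactone 18, at a stage where the diketone can no longer enolise.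

**Step 12.** The risk is attack of the organometallic on a ketone or lactone, or consumption by the N–H, on a crowded enone. Fallback, from 18 back to 19 with no new compound: radical conjugate ethylation with Et3B and a trace of O2 in wet THF, which proceeds through an ethyl radical and a boron enolate under neutral conditions, followed by the same Et3N equilibration.

## Further compounds

F1 | step 13 | N-benzyloxycarbonyl nine-membered keto imide (22 with the benzyl carbamate on the lactam nitrogen) | CC[C@H]1[C@@H]2OC(=O)[C@@H](C)[C@@H]2C(=O)C[C@@H]([C@@H]2C[C@H](C)C(=O)O2)N(C(=O)OCc2ccccc2)C(=O)[C@@H]1CCCC(OC)OC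
F2 | step 2 | benzyl N-[(2S)-4-hydroxy-1-[methoxy(methyl)amino]-1-oxobutan-2-yl]carbamate | CON(C)C(=O)[C@H](CCO)NC(=O)OCc1ccccc1
F3 | step 2 | benzyl N-[(2S)-4-(tert-butyldimethylsilyloxy)-1-[methoxy(methyl)amino]-1-oxobutan-2-yl]carbamate | CON(C)C(=O)[C@H](CCO[Si](C)(C)C(C)(C)C)NC(=O)OCc1ccccc1
F4 | step 2 | benzyl N-[(2S)-4-(tert-butyldimethylsilyloxy)-1-oxobutan-2-yl]carbamate | O=C[C@H](CCO[Si](C)(C)C(C)(C)C)NC(=O)OCc1ccccc1
F5 | step 2 | ethyl (4S,5S)-5-(benzyloxycarbonylamino)-7-(tert-butyldimethylsilyloxy)-4-hydroxy-2-methylideneheptanoate | CCOC(=O)C(=C)C[C@H](O)[C@H](CCO[Si](C)(C)C(C)(C)C)NC(=O)OCc1ccccc1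
F6 | step 2 | benzyl N-[(1S)-3-(tert-butyldimethylsilyloxy)-1-[(2S)-4-methylidene-5-oxooxolan-2-yl]propyl]carbamate | CC(C)(C)[Si](C)(C)OCC[C@H](NC(=O)OCc1ccccc1)[C@@H]1CC(=C)C(=O)O1
F7 | step 7 | (3S)-3-(benzyloxycarbonylamino)-3-[(2S,4S)-4-methyl-5-oxooxolan-2-yl]propanoic acid | OC(=O)C[C@H](NC(=O)OCc1ccccc1)[C@@H]1C[C@H](C)C(=O)O1
F8 | step 7 | benzyl N-[(1S)-3-(benzotriazol-1-yl)-1-[(2S,4S)-4-methyl-5-oxooxolan-2-yl]-3-oxopropyl]carbamate | O=C(C[C@H](NC(=O)OCc1ccccc1)[C@@H]1C[C@H](C)C(=O)O1)n1nnc2ccccc12
F9 | step 11 | allyl (2S)-2-[(1S,5R)-1-[(3S)-3-(benzyloxycarbonylamino)-3-[(2S,4S)-4-methyl-5-oxooxolan-2-yl]propanoyl]-5-(tert-butyldimethylsilyloxy)-3-(4,4-dimethoxybutyl)-2-oxocyclopent-3-en-1-yl]propanoate | C=CCOC(=O)[C@@H](C)[C@@]1(C(=O)C[C@H](NC(=O)OCc2ccccc2)[C@@H]2C[C@H](C)C(=O)O2)[C@H](O[Si](C)(C)C(C)(C)C)C=C(CCCC(OC)OC)C1=O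
F10 | step 11 | the 5-hydroxy compound from F9 (silyl group removed) | C=CCOC(=O)[C@@H](C)[C@@]1(C(=O)C[C@H](NC(=O)OCc2ccccc2)[C@@H]2C[C@H](C)C(=O)O2)[C@H](O)C=C(CCCC(OC)OC)C1=O
F11 | step 11 | the trans hydroxy acid from F10 (allyl group removed) | OC(=O)[C@@H](C)[C@@]1(C(=O)C[C@H](NC(=O)OCc2ccccc2)[C@@H]2C[C@H](C)C(=O)O2)[C@H](O)C=C(CCCC(OC)OC)C1=O
F0 | step 12 | none | none
A1 | alternative 1 | mixed bromoacetal of the nine-membered (Z)-cycloalkenol with bridging azepanone | CC[C@H]1[C@H](OC(OCC)C(C)Br)/C=C\C[C@@H]([C@@H]2C[C@H](C)C(=O)O2)N2CCCC[C@H]1C2=O
A2 | alternative 1 | cis-fused lactol ethyl ether with ring carbinol | CC[C@H]1[C@@H]2OC(OCC)[C@@H](C)[C@@H]2C(O)C[C@@H]([C@@H]2C[C@H](C)C(=O)O2)N2CCCC[C@H]1C2=O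
A3 | alternative 2 | N-(2,4-dimethoxybenzyl)-2-[(E)-but-1-enyl]-3-(tert-butyldimethylsilyloxy)-5-(tert-butyldimethylsilyloxymethyl)pyrrolidine (2,3-trans drawn; the configuration at C2 is a design choice) | CC/C=C/[C@H]1[C@H](O[Si](C)(C)C(C)(C)C)C[C@@H](CO[Si](C)(C)C(C)(C)C)N1Cc1ccc(OC)cc1OC
A4 | alternative 2 | 6-chlorohexanoyl fluoride | O=C(F)CCCCCCl
A5 | alternative 2 | N-dimethoxybenzyl nine-membered lactam with E ring alkene | CC[C@H]1/C=C/[C@H](O[Si](C)(C)C(C)(C)C)C[C@@H](CO[Si](C)(C)C(C)(C)C)N(Cc2ccc(OC)cc2OC)C(=O)[C@@H]1CCCCCl
A6 | alternative 3 | aldehyde carrying the 4-bromo-3-propylidene caprolactam (bromide carbon and alkene geometry undefined) | O=C[C@H]([C@H](C)C(=O)OC)[C@@H](O[Si](C)(C)C(C)(C)C)C[C@@H]([C@@H]1C[C@H](C)C(=O)O1)N1CCCC(Br)C(=CCC)C1=O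
A7 | alternative 3 | bridged hydroxy ester with unsaturated azepanone | CC[C@H]1[C@H](O)[C@H]([C@H](C)C(=O)OC)[C@@H](O[Si](C)(C)C(C)(C)C)C[C@@H]([C@@H]2C[C@H](C)C(=O)O2)N2CCCC=C1C2=O
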